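## Retrosynthetic overview

- **Feature:** in each half, saturated ring B (C1, C2, C3, C4, C4a, C8a; tetralin numbering with C1 methyl, C4 isopropyl, C6 methyl, C8 OH) is the trans-p-menthane ring of (+)-menthone. Its C=O is C4a and its free alpha-CH2 is C8a, so phenol ring A lacks only C5, C6, C7 and C8.
- **Last disconnection:** the C7–C5' biaryl bond, made by Suzuki–Miyaura coupling of a C7 boronate with a C5 bromide. Both come from one MOM ether of the monomer phenol.
- **Monomer phenol:** from the ring A cyclohexene-4a,8-diol by oxidation at C8 and loss of the C4a hydroxyl as water.
- **Ring A:** closed at C6=C7 by ring-closing metathesis of a diene diol. The C8a arm (C8, C7) comes from acrolein by aldol addition, and the C4a arm (C5, C6, C6 methyl) from 2-methylallylmagnesium chloride.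
- **Ring order:** ring B is bought, ring A is closed in step 5 and made aromatic in step 7, and one sequence feeds both halves.

Key step: step 5

Assumption (axis): the target structure gives no descriptor for the tetra-ortho-substituted C7–C5' axis. The coupling may therefore give two atropodiastereomers, which would be separated by chromatography, and either one matches the structure given.

Assumption (provisional centres): C8, C8a and C4a are carried as diastereomer mixtures and drawn without configuration, because all three become sp2 on aromatisation. C1 stays S and C4 stays R (tetralin numbering) in every compound.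

Assumption (supply): (+)-menthone, (2R,5S), is taken as a commercial single enantiomer free of its C4 epimer, and 2-methylallylmagnesium chloride as the commercial THF solution.

## Route

Step 1
Reactants: 1 (+)-menthone, (2R,5S)-5-methyl-2-(propan-2-yl)cyclohexan-1-one; 2 acrolein
Product: 4 acrolein aldol adduct (3S,6R)-2-(1-hydroxyprop-2-en-1-yl)-3-methyl-6-(propan-2-yl)cyclohexan-1-one, via kinetic lithium enolate 3 (not isolated)
Conditions: LiN(iPr)2 (1.1 equiv), THF, −78 °C; 2, −78 °C; aq NH4Cl at −78 °C
Reagents that add atoms: acrolein (2), C=CC=O
Why: Directed aldol addition in which the bulky amide removes a proton from the unhindered C8a methylene under kinetic control and leaves C4–H untouched, the lithium enolate then attacks the acrolein carbonyl (1,2-addition) at low temperature, and the new centres C8a and C8 need no control because both become sp2 in step 7.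

Step 2
Reactants: 4 acrolein aldol adduct
Product: 5 triethylsilyl ether of 4 (C8–OSiEt3, C4a ketone)
Conditions: Et3SiCl, imidazole, DMF, 0 °C to rt
Reagents that add atoms: chlorotriethylsilane, CC[Si](Cl)(CC)CC
Why: Imidazole-promoted silylation of the secondary carbinol, which masks the hydroxyl so that no aldolate (and so no retro-aldol cleavage) can arise in step 3, under conditions too weakly basic to enolise the ketone toward C4.

Step 3
Reactants: 5 triethylsilyl ether; 6 2-methylallylmagnesium chloride (THF solution)
Product: 7 tertiary alcohol (3S,6R)-3-methyl-1-(2-methylprop-2-en-1-yl)-6-(propan-2-yl)-2-[1-(triethylsilyloxy)prop-2-en-1-yl]cyclohexan-1-ol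
Conditions: 6 (2 equiv), THF, −78 to 0 °C; aq NH4Cl
Reagents that add atoms: 2-methylallylmagnesium chloride (6), CC(=C)C[Mg]Cl
Why: Grignard 1,2-addition of an allylic reagent through a six-membered cyclic transition state, which is fast even on doubly alpha-branched ketones and outruns enolisation, with the C4a configuration set by approach from the less hindered face but irrelevant since it is erased in step 7, and with C4 no longer epimerisable once the carbonyl is consumed.

Step 4
Reactants: 7 tertiary alcohol
Product: 8 diene diol (3S,6R)-2-(1-hydroxyprop-2-en-1-yl)-3-methyl-1-(2-methylprop-2-en-1-yl)-6-(propan-2-yl)cyclohexan-1-ol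
Conditions: HF·pyridine, pyridine, THF, 0 °C to rt
Reagents that add atoms: none
Why: Fluoride-driven cleavage of the Si–O bond (silyl ether deprotection), buffered by pyridine so that neither the tertiary homoallylic alcohol nor the allylic alcohol ionises.

Step 5
Reactants: 8 diene diol
Product: 9 ring A cyclohexene diol (1S,4R)-1,6-dimethyl-4-(propan-2-yl)-1,2,3,4,4a,5,8,8a-octahydronaphthalene-4a,8-diol (route numbering, C6=C7 alkene)
Conditions: second-generation Grubbs catalyst RuCl2(=CHPh)(PCy3)(SIMes) (5 mol %), CH2Cl2 (0.005 M), 40 °C, argon sparge
Reagents that add atoms: none
Why: Ring-closing olefin metathesis by the Chauvin mechanism, in which the ruthenium benzylidene exchanges with the monosubstituted C7 vinyl group, the C7 alkylidene adds across the 1,1-disubstituted C6 alkene of the neighbouring arm to give a ruthenacyclobutane, and cycloreversion releases the C6=C7 alkene and a ruthenium methylidene that carries the chain while ethylene escapes. The closest known reaction type is the closure of 1,7-dienes bearing one terminal and one 2-methylallyl alkene to 1-methylcyclohexenes with carbene-ligated ruthenium catalysts, free allylic and tertiary alcohols included. Ring A closes as a six-membered carbocycle with the new double bond endocyclic, fused to ring B along C4a–C8a. No stereocentre is formed, C8, C8a and C4a stay as they are, and C1 and C4 are remote from every reacting bond. The selectivity needed is ring closure over intermolecular metathesis, and it is secured by the two arms sitting gauche on adjacent ring carbons in both the cis and the trans diastereomers, by the reluctance of the 1,1-disubstituted alkene to homodimerise, and by high dilution.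

Step 6
Reactants: 9 ring A cyclohexene diol
Product: 10 ring A beta-hydroxy enone (C8 ketone, C6=C7 alkene, C4a OH; 1S,4R)
Conditions: MnO2 (activated, excess), CH2Cl2, rt
Reagents that add atoms: none
Why: Selective allylic alcohol oxidation by MnO2, in which the tertiary C4a hydroxyl cannot be oxidised and the neutral heterogeneous medium avoids early dehydration or retro-aldol opening.

Step 7
Reactants: 10 ring A beta-hydroxy enone
Product: 12 monomer phenol (5R,8S)-3,8-dimethyl-5-(propan-2-yl)-5,6,7,8-tetrahydronaphthalen-1-ol, via cross-conjugated dienone 11 (not isolated)
Conditions: p-TsOH·H2O (10 mol %), toluene, 60 °C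
Reagents that add atoms: none
Why: Acid-catalysed aldol-type dehydration in which enolisation of the C8 ketone toward C8a expels the protonated tertiary C4a hydroxyl to give the cross-conjugated dienone, whose doubly activated C5 methylene then loses a proton (keto–phenol tautomerisation) far faster than C4–H could, so ring A becomes aromatic, C1 and C4 keep their configuration, and the three provisional centres disappear.

Step 8
Reactants: 12 monomer phenol
Product: 13 methoxymethyl (MOM) ether of 12 (C8–OCH2OCH3)
Conditions: NaH, MOMCl, THF–DMF, 0 °C to rt
Reagents that add atoms: chloromethyl methyl ether, COCCl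
Why: Williamson-type O-alkylation of the sodium phenoxide by a reactive alpha-chloro ether, giving a base-stable group that serves as the lithiation director in step 9 and as the para director in step 10.

Step 9
Reactants: 13 MOM ether (first portion)
Product: 15 C7 pinacol boronate of 13, via C7 aryllithium 14 (not isolated)
Conditions: n-BuLi, TMEDA, Et2O, 0 °C; iPrOBpin, −78 °C to rt; aq NH4Cl
Reagents that add atoms: 2-isopropoxy-4,4,5,5-tetramethyl-1,3,2-dioxaborolane, CC(C)OB1OC(C)(C)C(C)(C)O1
Why: Directed ortho-metalation in which the MOM oxygens bind lithium and steer deprotonation to C7, the only free ortho position since C8a is substituted, while the tertiary benzylic C1–H is kinetically far less acidic and stays untouched, and the aryllithium is trapped by the borate ester with loss of isopropoxide.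

Step 10
Reactants: 13 MOM ether (second portion)
Product: 16 C5 bromide of 13
Conditions: NBS (1.0 equiv), MeCN, 0 °C, dark
Reagents that add atoms: N-bromosuccinimide, O=C1CCC(=O)N1Br
Why: Electrophilic aromatic bromination, for which NBS in acetonitrile is known to attack aryl ethers para to oxygen even between two ortho alkyl groups, C5 being that para site, while exclusion of light suppresses radical bromination at C1, C4 and the C6 methyl, and the site would be confirmed by an NOE between the remaining aryl H and the OCH2O group.

Step 11
Reactants: 15 C7 pinacol boronate; 16 C5 bromide
Product: 17 bis-MOM ether of the C7–C5' biaryl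
Conditions: Pd(OAc)2 (5 mol %), SPhos (10 mol %), K3PO4, toluene–H2O, 100 °C
Reagents that add atoms: none
Why: Suzuki–Miyaura coupling in which the bulky electron-rich biarylphosphine gives a monoligated zerovalent palladium species of the kind known to join two di-ortho-substituted partners, with no carbon stereocentre touched and the new axis left uncontrolled as stated in the assumption.

Step 12
Reactants: 17 bis-MOM biaryl
Product: 18 target CNP0145304.1
Conditions: conc. HCl (cat.), MeOH, 50 °C
Reagents that add atoms: none
Why: Acid-catalysed acetal exchange with methanol removes both MOM groups under conditions that do not ionise the benzylic C1–H and C4–H bonds, so all four stereocentres are kept.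

## Compound list

1 | (+)-menthone, (2R,5S) | O=C1C[C@@H](C)CC[C@@H]1C(C)C | starting material
2 | acrolein | C=CC=O | starting material
3 | kinetic lithium enolate of 1 (C4a–OLi, C4a=C8a), not isolated | [Li]OC1=C[C@@H](C)CC[C@@H]1C(C)C | intermediate
4 | acrolein aldol adduct (C8 and C8a epimers) | C=CC(O)C1C(=O)[C@@H](C(C)C)CC[C@@H]1C | intermediate
5 | triethylsilyl ether of 4 | C=CC(O[Si](CC)(CC)CC)C1C(=O)[C@@H](C(C)C)CC[C@@H]1C | intermediate
6 | 2-methylallylmagnesium chloride | CC(=C)C[Mg]Cl | starting material
7 | C4a tertiary alcohol with methallyl arm and silylated vinyl carbinol arm | C=CC(O[Si](CC)(CC)CC)C1C(O)(CC(C)=C)[C@@H](C(C)C)CC[C@@H]1C | intermediate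
8 | diene diol (metathesis precursor) | C=CC(O)C1C(O)(CC(C)=C)[C@@H](C(C)C)CC[C@@H]1C | intermediate
9 | ring A cyclohexene-4a,8-diol | CC1=CC(O)C2C(O)(C1)[C@@H](C(C)C)CC[C@@H]2C | intermediate
10 | ring A beta-hydroxy enone | CC1=CC(=O)C2C(O)(C1)[C@@H](C(C)C)CC[C@@H]2C | intermediate
11 | cross-conjugated dienone (keto tautomer of 12), not isolated | CC1=CC(=O)C2=C(C1)[C@@H](C(C)C)CC[C@@H]2C | intermediate
12 | monomer phenol, (1S,4R) in tetralin numbering | Cc1cc(O)c2c(c1)[C@@H](C(C)C)CC[C@@H]2C | intermediate
13 | MOM ether of 12 | Cc1cc(OCOC)c2c(c1)[C@@H](C(C)C)CC[C@@H]2C | intermediate
14 | C7 aryllithium of 13, not isolated | Cc1cc2c(c(OCOC)c1[Li])[C@@H](C)CC[C@@H]2C(C)C | intermediate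
15 | C7 pinacol boronate of 13 | Cc1cc2c(c(OCOC)c1B3OC(C)(C)C(C)(C)O3)[C@@H](C)CC[C@@H]2C(C)C | intermediate
16 | C5 bromide of 13 | Cc1cc(OCOC)c2c(c1Br)[C@@H](C(C)C)CC[C@@H]2C | intermediate
17 | bis-MOM ether of the C7–C5' biaryl | Cc1cc2c(c(OCOC)c1-c1c(C)cc(OCOC)c3c1[C@@H](C(C)C)CC[C@@H]3C)[C@@H](C)CC[C@@H]2C(C)C | intermediate
18 | CNP0145304.1 | Cc1cc2c(c(O)c1-c1c(C)cc(O)c3c1[C@@H](C(C)C)CC[C@@H]3C)[C@@H](C)CC[C@@H]2C(C)C | target

## Step count

- Total step count: 12
- Longest linear sequence: 11 (steps 1 to 8, then 9 or 10, then 11 and 12)

## Steps most likely to fail

**Step 11.** Transmetalation between two partners that each carry two ortho substituents may be so slow that protodeboronation of the boronate and reduction of the C–Br bond overtake C–C bond formation.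

The fallback is a Negishi coupling, which replaces boron by zinc and removes base and water. It sets out from 13, which is lithiated at C7 as in step 9 (14) and treated with ZnCl2 in THF to give the C7 arylzinc chloride F1. F1 is coupled with 16 under Pd2(dba)3/RuPhos in THF–NMP at 70 °C, a catalyst type known for tetra-ortho-substituted biaryls. The route is rejoined at 17.

**Step 5.** Ruthenium hydride species formed by catalyst decay may shift the free allylic alcohol to a saturated ketone (redox isomerisation). Slow loading at the crowded vinyl carbinol may also let intermolecular metathesis compete.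

The fallback moves ring closure ahead of the desilylation, so that the carbinol oxygen is capped during metathesis. It sets out from 7, which is closed with the same second-generation Grubbs catalyst in toluene at 80 °C to the silyl-protected ring A cyclohexene F2. Treating F2 with HF·pyridine then frees the C8 hydroxyl, and the route is rejoined at 9.

**Step 10.** Site selectivity between C5 and C7 may be poor, because C5 is shielded by the C4 isopropyl group and the C6 methyl.

The fallback makes the outcome independent of that choice by exhaustive bromination followed by site-selective debromination. It sets out from 13, which with NBS (2.2 equiv) in MeCN gives the 5,7-dibromide F3. One equivalent of n-BuLi in THF at −78 °C exchanges the bromine ortho to the MOM ether, where lithium is chelated, to give the 5-bromo-7-lithio arene F4. Protonation of F4 with aq NH4Cl rejoins the route at 16.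

## Further compounds

F1 | step 11 | C7 arylzinc chloride of 13 | Cc1cc2c(c(OCOC)c1[Zn]Cl)[C@@H](C)CC[C@@H]2C(C)C
F2 | step 5 | C8 triethylsilyl ether of ring A cyclohexene diol | CC1=CC(O[Si](CC)(CC)CC)C2C(O)(C1)[C@@H](C(C)C)CC[C@@H]2C
F3 | step 10 | 5,7-dibromide of 13 | Cc1c(Br)c(OCOC)c2c(c1Br)[C@@H](C(C)C)CC[C@@H]2C
F4 | step 10 | 5-bromo-7-lithio arene | Cc1c([Li])c(OCOC)c2c(c1Br)[C@@H](C(C)C)CC[C@@H]2C
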